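The runs are calculated for an exercise; the scatter is artificial.

If each partner charged made one target and each target stayed, Friday's flask, the one asked about, would hold target at a ceiling C, the partner charged over the substrate charged: 95.0% of the substrate. Partner, charged at less than substrate, is the limiting reagent there, and this one-to-one case is the zero of the scale.

| flask | substrate | partner | temperature | remark | time |
|---|---|---|---|---|---|
| Friday's | 0.020 M | 0.019 M | 25 °C | the very flask that is asked about, followed so far |  |
| Wednesday's | 0.020 M | 0.038 M | 25 °C | run made earlier |  |
| flask | 0.020 M | 0.0190 M | 25 °C |  | 4.0 h |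

| run | time / min | target / % |
|---|---|---|
| Friday's | 15.0 | 69.8 |
| Friday's | 50.0 | 77.6 |
| Friday's | 80.0 | 77.2 |
| Friday's | 120 | 77.2 |
| Friday's | 180 | 74.7 |
| Friday's | 240 | 70.9 |
| Wednesday's | 4.00 | 74.8 |
| Wednesday's | 6.00 | 83.5 |
| Wednesday's | 12.0 | 94.7 |
| Wednesday's | 20.0 | 95.3 |
| Wednesday's | 30.0 | 96.5 |
| Wednesday's | 50.0 | 93.4 |

(readings scatter by 1 percentage point)

- blue: at 4.0 h take out 90% of the by-product then present, then wait 4.0 h
- amber: change nothing and wait 4.0 h more
- red: at 4.0 h raise the temperature by 20 K, then wait 4.0 h
- ochre: at 4.0 h add partner, 100% of the amount charged, then wait 4.0 h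

- the volume of additions can be left aside
- the earlier runs do not show what temperature does; that part of a forecast is a guess

* target, in percent of the substrate first charged, at 4.0 h
* the option that brings most further target ("none" if no option brings more than 2 percentage points) (blue / amber / red / ochre / none)
* target present, in percent of the substrate first charged, after blue
* target present, in percent of the substrate first charged, after ochre

Two ways lead to target at 4.0 h in that flask. The charges give the ceiling, 95.0%. The readings give 70.9% at 240 min, and the line through the readings at 120 min and 180 min runs on to 72.2%, so the readings hold together, with a scatter of 1 percentage point on each. The ceiling stands 24 points above the last reading, so one way cheats. Wednesday's run tests the ceiling: with partner at 0.038 M its ceiling is the substrate charged, and it reads 96.5% at 30.0 min, against 77.6% for Friday's flask at 50.0 min. Friday's flask then reads 77.2% at 120 min and 70.9% at 240 min, a fall of 6.3 points against a scatter of 1 point, so the clause that each target stays fails there, and the readings stand. Their last value over the ceiling gives 74.6%: this is the return ρ, the share of the ceiling that stands as target at that time. It is a reading and carries the scatter. The reckoning here takes target near the last reading. Ochre lifts the ceiling of Friday's flask by 5 points, to the substrate charged.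

The forecast reads 71.5% at 4.0 h, ochre as best, 57% after blue and 77% after ochre, on this ground: “Adding partner pulls the remaining substrate into target”. The reckoning above names no best option, and there the two differ.

The simulation gives 71.5% at 4.0 h, red as best with a gain of 13 points, 64.0% after blue and 68.0% after ochre, a change of −3.5 points.

    substrate + partner → target + by-product (k = 0.228 M⁻¹ s⁻¹, Ea = 55.0 kJ mol⁻¹)
    partner ⇌ dormant form (K = 1.30, k = 6.98 × 10⁻⁴ s⁻¹, Ea = 98.0 kJ mol⁻¹, ΔH = −38.0 kJ mol⁻¹)
    target ⇌ isomer of the product (K = 0.610, k = 2.71 × 10⁻⁵ s⁻¹, Ea = 88.0 kJ mol⁻¹, ΔH = −63.0 kJ mol⁻¹)
    (constants at 25 °C)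

The return of Friday's flask comes to 75.3%. With the loss of target to isomer of the product taken out, that flask holds 93.0% rather than 71.5% at 4.0 h, which makes up 75% of what is missing, so this step is the main reason for the shortfall. Without it, red's gain in that flask falls from 13 points to 2 points. The neighbour flask with 0.011 M of partner has a ceiling of 55.0%, so ρ asks for 41.0% of target, and that flask holds 42.0%.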